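The ring is numbered as follows: C1 is the quaternary carbinol bearing C7H2OH, C2 and C5 carry the benzoates, C3=C4 is the alkene, and C6 is the secondary carbinol. The ring is cut at C1–C2 and C4–C5. In one flask, the Z-alkenylmagnesium from ethyl (Z)-3-iodoacrylate (C2–C4) adds once to the twofold-symmetric bis-Weinreb amide of L-tartrate acetonide (C5, C6, C1, C7), forming C4–C5. The enolate next to the second amide then closes C1–C2 onto the ester, giving a cis-fused ene-1,4-dione. The step exploits the tartrate pattern in C5–C6–C1–C7 and the symmetric O–C2–C3=C4–C5–O unit of the six-membered ring; hydroxyl-directed reduction later sets C2 and C5.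

Key step: step 2

Remark: the ring numbering of the opening paragraph is used for all compounds; 2 is assumed not to be purchasable and is made in step 1.

Step 1
Reactants: 1 dimethyl (4R,5R)-2,2-dimethyl-1,3-dioxolane-4,5-dicarboxylate
Product: 2 (4R,5R)-N4,N5-dimethoxy-N4,N5,2,2-tetramethyl-1,3-dioxolane-4,5-dicarboxamide
Conditions: MeNH(OMe)·HCl, i-PrMgCl, THF, −20 to 0 °C
Reagents that add atoms: N,O-dimethylhydroxylamine hydrochloride, CNOC.Cl
Why: Transamidation of both esters by the chloromagnesium amide of N,O-dimethylhydroxylamine (Weinreb amide formation) should proceed without enolisation of the dioxolane carbons, so the (4R,5R) configuration of L-tartrate is carried into 2.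

Step 2
Reactants: 2 (4R,5R)-N4,N5-dimethoxy-N4,N5,2,2-tetramethyl-1,3-dioxolane-4,5-dicarboxamide; 3 ethyl (Z)-3-iodoprop-2-enoate
Product: 7 (3aS,7aR)-N-methoxy-N,2,2-trimethyl-4,7-dioxo-3a,4,7,7a-tetrahydro-1,3-benzodioxole-3a-carboxamide, via alkenylmagnesium chloride 4 (not isolated), via chloromagnesium hemiaminal 5 (not isolated), via cyclised ketone hemiaminal 6 (not isolated)
Conditions: 3, i-PrMgCl·LiCl, THF, −78 °C; then 2, −78 to −40 °C; then LiN(i-Pr)2, −78 to −30 °C; aq. NH4Cl
Reagents that add atoms: none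
Why: Iodine–magnesium exchange gives the ester-chelated, configurationally stable Z-alkenylmagnesium 4, which adds once to twofold-symmetric 2 (Weinreb ketone synthesis) and forms C4–C5 as the chelated hemiaminal 5, so that no ketone and no acidic C6–H exist in the flask. LiN(i-Pr)2 then removes the only acidic proton, C1–H next to the second amide, and this exocyclic dioxolane enolate attacks the ester carbonyl held close by the Z alkene in an intramolecular Claisen (Dieckmann) condensation, a 6-(enolexo)-exo-trig closure that forms C1–C2 and gives 6; aqueous work-up unmasks the C5 ketone. The closest known reaction types are the single addition of Grignard reagents to tartrate bis-Weinreb amides and the Dieckmann cyclisation of ester or amide enolates. The one new stereocentre, C1, is fixed by the substrate: the chain is anchored on C6 of the dioxolane ring, so C2 can reach the planar enolate only on the face of C5 and takes the place of the former hydrogen, which gives the cis-fused bicycle and hence the C1/C6 cis-diol of the target with C7 on the opposite face. The step needs mono-addition, secured by the anionic hemiaminal and a slight excess of 2, retention of the Z geometry, secured by chelation below −40 °C, and no β-elimination of the ring oxygen from the enolate, secured by the orthogonal C–O bond of the dioxolane at low temperature.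

Step 3
Reactants: 7 (3aS,7aR)-N-methoxy-N,2,2-trimethyl-4,7-dioxo-3a,4,7,7a-tetrahydro-1,3-benzodioxole-3a-carboxamide
Product: 9 (1R,2S,5R,6S)-1,2,5,6-tetrahydroxy-N-methoxy-N-methylcyclohex-3-ene-1-carboxamide, via dihydroxy enedione 8 (not isolated)
Conditions: CF3CO2H/H2O (9:1), 0 °C; evaporate; then Me4NBH(OAc)3, MeCN/AcOH, −30 °C
Reagents that add atoms: none
Why: Acid hydrolysis of the acetonide frees the C1/C6 cis-diol (8), whose hydroxyls bind the triacetoxyborohydride and deliver hydride intramolecularly to the C2 and C5 carbonyls from the diol face (Evans–Saksena hydroxyl-directed 1,2-reduction), so that both new carbinols should form trans to the diol, as the target requires.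

Step 4
Reactants: 9 (1R,2S,5R,6S)-1,2,5,6-tetrahydroxy-N-methoxy-N-methylcyclohex-3-ene-1-carboxamide
Product: 12 (1S,2S,5R,6S)-1,6-dihydroxy-1-[methoxy(methyl)carbamoyl]cyclohex-3-ene-2,5-diyl dibenzoate, via cyclic phenylboronate 10 (not isolated), via dibenzoyl phenylboronate 11 (not isolated)
Conditions: PhB(OH)2, pyridine, 4 Å molecular sieves, rt; then BzCl, DMAP, 0 °C to rt; then pinacol, rt
Reagents that add atoms: benzoyl chloride, O=C(Cl)c1ccccc1
Why: Phenylboronic acid should esterify only the cis-vicinal C1/C6 diol as its five-membered cyclic boronate (10), DMAP-catalysed acylation with benzoyl chloride then takes the two remaining allylic secondary hydroxyls at C2 and C5 (11), and transesterification with pinacol releases the diol without touching a stereocentre.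

Step 5
Reactants: 12 (1S,2S,5R,6S)-1,6-dihydroxy-1-[methoxy(methyl)carbamoyl]cyclohex-3-ene-2,5-diyl dibenzoate
Product: 14 (1S,2S,5R,6S)-1,6-dihydroxy-1-(hydroxymethyl)cyclohex-3-ene-2,5-diyl dibenzoate, via hydroxy aldehyde 13 (not isolated)
Conditions: Cp2Zr(H)Cl, THF, rt; then NaBH4, MeOH, −20 °C
Reagents that add atoms: none
Why: Cp2Zr(H)Cl should reduce the Weinreb amide chemoselectively to the aldehyde 13 through a zirconium hemiaminal that collapses only on work-up, benzoates being inert to this hydride, and NaBH4 then reduces the aldehyde at low temperature (chemoselective carbonyl reduction) faster than any acyl migration; no stereocentre is affected.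

Compound list
1 | dimethyl (4R,5R)-2,2-dimethyl-1,3-dioxolane-4,5-dicarboxylate (dimethyl 2,3-O-isopropylidene-L-tartrate) | COC(=O)[C@@H]1OC(C)(C)O[C@H]1C(=O)OC | starting material
2 | (4R,5R)-N4,N5-dimethoxy-N4,N5,2,2-tetramethyl-1,3-dioxolane-4,5-dicarboxamide | CON(C)C(=O)[C@@H]1OC(C)(C)O[C@H]1C(=O)N(C)OC | intermediate
3 | ethyl (Z)-3-iodoprop-2-enoate | CCOC(=O)/C=C\I | starting material
4 | ethyl (Z)-3-(chloromagnesio)prop-2-enoate | CCOC(=O)/C=C\[Mg]Cl | intermediate
5 | chloromagnesium alkoxide of the mono-adduct, ethyl (Z)-4-hydroxy-4-[methoxy(methyl)amino]-4-[(4R,5R)-5-[methoxy(methyl)carbamoyl]-2,2-dimethyl-1,3-dioxolan-4-yl]but-2-enoate (hemiaminal carbon undefined) | CCOC(=O)/C=C\C(O[Mg]Cl)(N(C)OC)[C@@H]1OC(C)(C)O[C@H]1C(=O)N(C)OC | intermediate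
6 | chloromagnesium alkoxide of the cis-fused 7-hydroxy-7-[methoxy(methyl)amino]-4-oxo bicycle (ring fusion as in 7, hemiaminal carbon undefined) | O=C1C=CC(O[Mg]Cl)(N(C)OC)[C@@H]2OC(C)(C)O[C@]12C(=O)N(C)OC | intermediate
7 | (3aS,7aR)-N-methoxy-N,2,2-trimethyl-4,7-dioxo-3a,4,7,7a-tetrahydro-1,3-benzodioxole-3a-carboxamide | O=C1C=CC(=O)[C@@H]2OC(C)(C)O[C@]12C(=O)N(C)OC | intermediate
8 | (1S,6R)-1,6-dihydroxy-N-methoxy-N-methyl-2,5-dioxocyclohex-3-ene-1-carboxamide | O=C1C=CC(=O)[C@H](O)[C@@]1(O)C(=O)N(C)OC | intermediate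
9 | (1R,2S,5R,6S)-1,2,5,6-tetrahydroxy-N-methoxy-N-methylcyclohex-3-ene-1-carboxamide | O[C@H]1C=C[C@@H](O)[C@H](O)[C@@]1(O)C(=O)N(C)OC | intermediate
10 | cyclic phenylboronate of 9 across the C1 and C6 hydroxyls (C2 and C5 hydroxyls free, trans to the boronate oxygens) | O[C@H]1C=C[C@@H](O)[C@@H]2OB(c3ccccc3)O[C@]12C(=O)N(C)OC | intermediate
11 | C2,C5-dibenzoate of phenylboronate 10 | O=C(O[C@H]1C=C[C@@H](OC(=O)c3ccccc3)[C@@H]2OB(c4ccccc4)O[C@]12C(=O)N(C)OC)c1ccccc1 | intermediate
12 | (1S,2S,5R,6S)-1,6-dihydroxy-1-[methoxy(methyl)carbamoyl]cyclohex-3-ene-2,5-diyl dibenzoate | O=C(O[C@H]1C=C[C@@H](OC(=O)c2ccccc2)[C@H](O)[C@@]1(O)C(=O)N(C)OC)c1ccccc1 | intermediate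
13 | (1S,2S,5R,6S)-1-formyl-1,6-dihydroxycyclohex-3-ene-2,5-diyl dibenzoate | O=C(O[C@H]1C=C[C@@H](OC(=O)c2ccccc2)[C@H](O)[C@@]1(O)C=O)c1ccccc1 | intermediate
14 | (1S,2S,5R,6S)-1,6-dihydroxy-1-(hydroxymethyl)cyclohex-3-ene-2,5-diyl dibenzoate (CNP0212417.1) | O=C(O[C@H]1C=C[C@@H](OC(=O)c2ccccc2)[C@H](O)[C@@]1(O)CO)c1ccccc1 | target

Total step count: 5. Longest linear sequence: 5 steps (1 → 2 → 7 → 9 → 12 → 14); 3 is a purchased building block.

Steps most likely to fail

Step 2. Possible failures are double addition of 4 to 2, decomposition or Z-to-E isomerisation of 4 before it adds to the amide, base-induced fragmentation of the N-methoxy amide or β-elimination from the C1 enolate, and incomplete ring closure. Fallback, setting out from 2 and coming back at 7: the two bonds are made in separate operations with C2 at the aldehyde level.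
- One amide of 2 should be reduced with i-Bu2AlH (−78 °C) to the aldehyde (4R,5R)-5-formyl-N-methoxy-N,2,2-trimethyl-1,3-dioxolane-4-carboxamide F1.
- Addition of (Z)-3,3-diethoxyprop-1-enyllithium (from (Z)-1-bromo-3,3-diethoxyprop-1-ene and t-BuLi, −78 °C) should give the Z-allylic alcohol acetal F2, which forms C4–C5; the carbinol epimers are of no consequence.
- TBSOTf/2,6-lutidine should give the silyl ether F3, and mild acetal hydrolysis (oxalic acid, wet silica) the Z-enal F4.
- LiN(i-Pr)2 at −78 °C should close C1–C2 by intramolecular aldol addition of the amide enolate, again cis-fused by the ring, to give the hydroxy silyl ether F5.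
- Bu4NF should give the diol F6, and Dess–Martin oxidation of both allylic alcohols returns 7.

Step 3. Possible failures are dehydration of 8 (enolisation at C6, loss of the C1 hydroxyl) with aromatisation to a hydroxyquinone, conjugate hydride addition to the enedione, and lactonisation of the C5 hydroxyl onto the amide.

Step 5. Possible failures are hydrozirconation of the ring alkene, hydride consumption by the free hydroxyls with incomplete amide reduction, and loss or migration of the benzoates during the borohydride stage. Fallback, setting out from 9 and coming back at 14: the amide is reduced before any benzoate is present.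
- 9 is converted (2,2-dimethoxypropane, camphorsulfonic acid) to the C1/C6 acetonide F7.
- LiAlH4 (THF, −40 °C) should reduce the Weinreb amide to the aldehyde F8, and NaBH4 should give the triol F9.
- The primary hydroxyl is silylated (TBSCl, imidazole) to the silyl ether F10, and the two allylic hydroxyls are benzoylated (BzCl, DMAP, pyridine) to the dibenzoate F11.
- Aqueous CF3CO2H removes the acetonide and the silyl ether to give 14.

Further compounds
F1 | step 2 | (4R,5R)-5-formyl-N-methoxy-N,2,2-trimethyl-1,3-dioxolane-4-carboxamide | CON(C)C(=O)[C@@H]1OC(C)(C)O[C@H]1C=O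
F2 | step 2 | (4R,5S)-5-[(Z)-4,4-diethoxy-1-hydroxybut-2-enyl]-N-methoxy-N,2,2-trimethyl-1,3-dioxolane-4-carboxamide (carbinol epimers) | CON(C)C(=O)[C@@H]1OC(C)(C)O[C@H]1C(O)/C=C\C(OCC)OCC
F3 | step 2 | tert-butyldimethylsilyl ether of F2 | CON(C)C(=O)[C@@H]1OC(C)(C)O[C@H]1C(O[Si](C)(C)C(C)(C)C)/C=C\C(OCC)OCC
F4 | step 2 | (4R,5R)-5-[(Z)-1-(tert-butyldimethylsilyloxy)-4-oxobut-2-enyl]-N-methoxy-N,2,2-trimethyl-1,3-dioxolane-4-carboxamide | CON(C)C(=O)[C@@H]1OC(C)(C)O[C@H]1C(O[Si](C)(C)C(C)(C)C)/C=C\C=O
F5 | step 2 | cis-fused aldol product with C2 hydroxyl and C5 silyl ether (acetonide and amide as in 7, epimers at C2 and C5) | OC1C=CC(O[Si](C)(C)C(C)(C)C)[C@@H]2OC(C)(C)O[C@]12C(=O)N(C)OC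
F6 | step 2 | cis-fused C2,C5-diol acetonide amide (epimers at C2 and C5) | OC1C=CC(O)[C@@H]2OC(C)(C)O[C@]12C(=O)N(C)OC
F7 | step 5 | C1/C6 acetonide of 9 | O[C@H]1C=C[C@@H](O)[C@@H]2OC(C)(C)O[C@]12C(=O)N(C)OC
F8 | step 5 | C1/C6 acetonide of the C2,C5-dihydroxy C7 aldehyde | O[C@H]1C=C[C@@H](O)[C@@H]2OC(C)(C)O[C@]12C=O
F9 | step 5 | C1/C6 acetonide of the C2,C5,C7-triol | O[C@H]1C=C[C@@H](O)[C@@H]2OC(C)(C)O[C@]12CO
F10 | step 5 | C7 tert-butyldimethylsilyl ether of F9 | O[C@H]1C=C[C@@H](O)[C@@H]2OC(C)(C)O[C@]12CO[Si](C)(C)C(C)(C)C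
F11 | step 5 | C2,C5-dibenzoate of F10 | O=C(O[C@H]1C=C[C@@H](OC(=O)c3ccccc3)[C@@H]2OC(C)(C)O[C@]12CO[Si](C)(C)C(C)(C)C)c1ccccc1
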